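Atoms carry eudesmane numbers. The tetrasubstituted C4=C5 alkene shared by rings A and B, with the oxygen on C3 next to it, is read as a Δ4-3-ketone. Ring A is closed on a preformed ring B by joining C3, as an acylium ion, to C4 of an exocyclic ethylidene on C5. This intramolecular alkene acylation makes the C3–C4 bond and the enone in one operation, is blind to the E/Z geometry of the ethylidene and lets the C7 epimers funnel into the equatorial isomer. The precursor is a monocyclic keto acid whose only fixed stereocentre, the quaternary C10, comes from an asymmetric imine Michael reaction; hydride reduction then sets C3 and C8.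

Key step: step 5

Remark: 7-methyl-1,4-dioxaspiro[4.5]decan-8-one and (E)-3-methylpent-2-enoic acid are taken as catalogue compounds; β denotes the face of the C10 methyl group, and C11–C13 are the carbons of the acrylate unit.

Step 1
Reactants: 1 7-methyl-1,4-dioxaspiro[4.5]decan-8-one (racemic); 2 (R)-1-phenylethylamine; 3 methyl acrylate
Product: 6 methyl 3-[(7R)-7-methyl-8-oxo-1,4-dioxaspiro[4.5]decan-7-yl]propanoate, via ketimine 4 (not isolated), via alkylated ketimine 5 (not isolated)
Conditions: 2, 4 Å MS, toluene, reflux; 3 (neat), 40 °C; 20% aq. AcOH, THF, rt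
Reagents that add atoms: water, O
Why: Asymmetric Michael reaction of a chiral ketimine, which reacts through its more substituted secondary enamine tautomer in a cyclic aza-ene-like transition state, so that the (R)-1-phenylethyl group directs methyl acrylate to one face of the methyl-bearing carbon and should set the quaternary C10 centre (R) from either enantiomer of 1.

Step 2
Reactants: 6 methyl 3-[(7R)-7-methyl-8-oxo-1,4-dioxaspiro[4.5]decan-7-yl]propanoate
Product: 7 methyl 3-[(7R)-8-ethylidene-7-methyl-1,4-dioxaspiro[4.5]decan-7-yl]propanoate (E/Z mixture)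
Conditions: EtPPh3Br, KOtBu, THF, 0 °C → reflux
Reagents that add atoms: ethyltriphenylphosphonium bromide, CC[P+](c1ccccc1)(c1ccccc1)c1ccccc1.[Br-]
Why: Wittig olefination with a non-stabilised ylide, which should attack the ketone in preference to the ester and the acetal and whose E/Z outcome is irrelevant because both isomers converge in step 5.

Step 3
Reactants: 7 methyl 3-[(7R)-8-ethylidene-7-methyl-1,4-dioxaspiro[4.5]decan-7-yl]propanoate
Product: 9 3-[(1R)-2-ethylidene-1-methyl-5-oxocyclohexyl]propanoic acid (E/Z mixture), via lithium carboxylate 8 (not isolated)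
Conditions: LiOH·H2O, THF/MeOH/H2O, rt; then 2 M HCl (pH 1), rt
Reagents that add atoms: lithium hydroxide, [Li+].[OH-]; water, O
Why: Ester saponification followed in the same pot by acid-catalysed acetal hydrolysis, under conditions too mild to protonate the trisubstituted alkene or to touch the quaternary centre.

Step 4
Reactants: 9 3-[(1R)-2-ethylidene-1-methyl-5-oxocyclohexyl]propanoic acid
Product: 10 3-[(1R)-2-ethylidene-4-(2-methoxy-2-oxoethyl)-1-methyl-5-oxocyclohexyl]propanoic acid (mixture at the new centre C7 and of alkene isomers)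
Conditions: LiN(iPr)2 (2.2 equiv), THF, −78 °C; BrCH2CO2Me, DMPU, −78 → −40 °C; 1 M HCl work-up
Reagents that add atoms: methyl bromoacetate, COC(=O)CBr
Why: Enolate alkylation of the carboxylate/ketone dianion, in which kinetic deprotonation should occur at C7 rather than at the neopentyl C9 while the lithium carboxylate stays inert, the new C7 centre being left uncontrolled because it is equilibrated in step 5.

Step 5
Reactants: 10 3-[(1R)-2-ethylidene-4-(2-methoxy-2-oxoethyl)-1-methyl-5-oxocyclohexyl]propanoic acid
Product: 13 methyl 3,8-dioxo-13-noreudesm-4-en-12-oate (7β-CH2CO2Me; 10β-CH3), via acyl chloride 11 (not isolated), via chloro ketone 12 (not isolated)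
Conditions: (COCl)2, DMF (cat.), CH2Cl2, 0 °C, concentrate; SnCl4, CH2Cl2, −78 → −20 °C; DBU, CH2Cl2, rt
Reagents that add atoms: none
Why: Oxalyl chloride converts the acid into acyl chloride 11, SnCl4 ionises it to an acylium ion that attacks the exocyclic ethylidene at C4 to leave a tertiary cation at C5, chloride capture gives 12, and DBU eliminates HCl into conjugation to give the Δ4-3-ketone. The closest known reaction type is the intramolecular Friedel–Crafts-type acylation of an alkene by an acyl chloride (Darzens–Nenitzescu reaction). Ring A closes in the 6-endo-trig mode through the new C3–C4 bond. C3, C4 and C5 all end up sp2, so the E and Z ethylidene isomers of 10 should give the same product, and the C7 epimers should converge under DBU on the equatorial 7β isomer, controlled by the axial C10 methyl group of the newly formed bicycle. The step needs attack at C4 rather than C5, secured by the tertiary cation and by the six- over five-membered ring, and reaction of the acylium ion with the alkene rather than with the C8 ketone or the ester, secured by the low temperature at which the ketone does not enolise.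

Step 6
Reactants: 13 methyl 3,8-dioxo-13-noreudesm-4-en-12-oate
Product: 15 3β-hydroxy-13-noreudesm-4-en-8β,12-olide (cis-fused γ-lactone), via diol ester 14 (not isolated)
Conditions: NaBH4, CeCl3·7H2O, MeOH, −78 → 0 °C; PPTS (cat.), CH2Cl2, rt
Reagents that add atoms: none
Why: Luche reduction (1,2-selective) in which hydride should approach both carbonyl groups from the α face, the β face being shielded by the axial C10 methyl group, giving the pseudo-equatorial 3β alcohol and the axial 8β alkoxide, the latter closing the cis-fused γ-lactone onto the 7β side chain.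

Step 7
Reactants: 15 3β-hydroxy-13-noreudesm-4-en-8β,12-olide
Product: 18 3β-hydroxyeudesma-4,11(13)-dien-8β,12-olide, via Mannich base 16 (not isolated), via ammonium iodide 17 (not isolated)
Conditions: LiN(iPr)2 (2.3 equiv), THF, −78 °C; Me2N=CH2 I (Eschenmoser's salt), −78 °C → rt; MeI, MeOH, rt; aq. NaHCO3, EtOAc
Reagents that add atoms: Eschenmoser's salt (N,N-dimethylmethyleneiminium iodide), C=[N+](C)C.[I-]
Why: α-Methylenation of a lactone by Mannich reaction of its lithium enolate with Eschenmoser's salt (the hydroxyl being carried as its alkoxide), N-methylation and Hofmann-type elimination, which can only give the exocyclic C11=C13 alkene.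

Step 8
Reactants: 18 3β-hydroxyeudesma-4,11(13)-dien-8β,12-olide; 19 (E)-3-methylpent-2-enoic acid
Product: 20 3β-[(E)-3-methylpent-2-enoyloxy]eudesma-4,11(13)-dien-8β,12-olide
Conditions: 19, EDC·HCl, DMAP, CH2Cl2, 0 °C → rt
Reagents that add atoms: none
Why: Steglich esterification of the allylic 3β-hydroxyl, which proceeds at oxygen with retention at C3 under conditions mild enough to keep the E-configured β,β-disubstituted enoate and the methylene lactone intact.

Step 9
Reactants: 20 3β-[(E)-3-methylpent-2-enoyloxy]eudesma-4,11(13)-dien-8β,12-olide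
Product: 22 methyl 8β-hydroxy-3β-[(E)-3-methylpent-2-enoyloxy]eudesma-4,11(13)-dien-12-oate, via lithium carboxylate 21 (not isolated)
Conditions: LiOH·H2O (1.05 equiv), THF/H2O, 0 °C; concentrate; MeI, DMF, 0 °C → rt
Reagents that add atoms: lithium hydroxide, [Li+].[OH-]; iodomethane, CI
Why: Chemoselective saponification of the strained, unhindered γ-lactone in preference to the hindered β,β-disubstituted enoate, followed by SN2 O-methylation of the carboxylate, which should deliver the methyl ester without passing through the free hydroxy acid that would relactonise.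

Step 10
Reactants: 22 methyl 8β-hydroxy-3β-[(E)-3-methylpent-2-enoyloxy]eudesma-4,11(13)-dien-12-oate
Product: 23 methyl 8β-acetoxy-3β-[(E)-3-methylpent-2-enoyloxy]eudesma-4,11(13)-dien-12-oate (CNP0118541.1)
Conditions: Ac2O, DMAP, pyridine, CH2Cl2, 0 °C
Reagents that add atoms: acetic anhydride, CC(=O)OC(C)=O
Why: DMAP-catalysed acetylation of the axial 8β-hydroxyl with retention of configuration, run cold so that acylation should outpace relactonisation.

Compound list
1 | 7-methyl-1,4-dioxaspiro[4.5]decan-8-one (racemic) | CC1CC2(CCC1=O)OCCO2 | starting material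
2 | (R)-1-phenylethylamine | C[C@@H](N)c1ccccc1 | starting material
3 | methyl acrylate | C=CC(=O)OC | starting material
4 | N-[(R)-1-phenylethyl] ketimine of 1 | CC1CC2(CCC1=N[C@H](C)c1ccccc1)OCCO2 | intermediate
5 | ketimine of 6 (C-alkylated at the methyl-bearing carbon) | COC(=O)CC[C@]1(C)CC2(CCC1=N[C@H](C)c1ccccc1)OCCO2 | intermediate
6 | methyl 3-[(7R)-7-methyl-8-oxo-1,4-dioxaspiro[4.5]decan-7-yl]propanoate | COC(=O)CC[C@]1(C)CC2(CCC1=O)OCCO2 | intermediate
7 | methyl 3-[(7R)-8-ethylidene-7-methyl-1,4-dioxaspiro[4.5]decan-7-yl]propanoate (E/Z mixture) | COC(=O)CC[C@]1(C)CC2(CCC1=CC)OCCO2 | intermediate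
8 | lithium 3-[(7R)-8-ethylidene-7-methyl-1,4-dioxaspiro[4.5]decan-7-yl]propanoate | [Li+].[O-]C(=O)CC[C@]1(C)CC2(CCC1=CC)OCCO2 | intermediate
9 | 3-[(1R)-2-ethylidene-1-methyl-5-oxocyclohexyl]propanoic acid (E/Z mixture) | OC(=O)CC[C@]1(C)CC(=O)CCC1=CC | intermediate
10 | 3-[(1R)-2-ethylidene-4-(2-methoxy-2-oxoethyl)-1-methyl-5-oxocyclohexyl]propanoic acid (epimers at C7, E/Z mixture) | OC(=O)CC[C@]1(C)CC(=O)C(CC(=O)OC)CC1=CC | intermediate
11 | acyl chloride of 10 | ClC(=O)CC[C@]1(C)CC(=O)C(CC(=O)OC)CC1=CC | intermediate
12 | methyl 5-chloro-3,8-dioxo-13-noreudesman-12-oate (mixture of diastereomers, 10β-methyl) | COC(=O)CC1CC2(Cl)C(C)C(=O)CC[C@]2(C)CC1=O | intermediate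
13 | methyl 3,8-dioxo-13-noreudesm-4-en-12-oate (7β side chain, 10β-methyl) | COC(=O)C[C@H]1CC2=C(C)C(=O)CC[C@]2(C)CC1=O | intermediate
14 | methyl 3β,8β-dihydroxy-13-noreudesm-4-en-12-oate | COC(=O)C[C@H]1CC2=C(C)[C@@H](O)CC[C@]2(C)C[C@H]1O | intermediate
15 | 3β-hydroxy-13-noreudesm-4-en-8β,12-olide | O=C1C[C@H]2CC3=C(C)[C@@H](O)CC[C@]3(C)C[C@H]2O1 | intermediate
16 | 13-(dimethylamino)-3β-hydroxyeudesm-4-en-8β,12-olide (mixture at C11) | O=C1C(CN(C)C)[C@H]2CC3=C(C)[C@@H](O)CC[C@]3(C)C[C@H]2O1 | intermediate
17 | N-methyl ammonium iodide of 16 | O=C1C(C[N+](C)(C)C)[C@H]2CC3=C(C)[C@@H](O)CC[C@]3(C)C[C@H]2O1.[I-] | intermediate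
18 | 3β-hydroxyeudesma-4,11(13)-dien-8β,12-olide | O=C1C(=C)[C@H]2CC3=C(C)[C@@H](O)CC[C@]3(C)C[C@H]2O1 | intermediate
19 | (E)-3-methylpent-2-enoic acid | OC(=O)/C=C(\C)CC | starting material
20 | 3β-[(E)-3-methylpent-2-enoyloxy]eudesma-4,11(13)-dien-8β,12-olide | O=C1C(=C)[C@H]2CC3=C(C)[C@@H](OC(=O)/C=C(\C)CC)CC[C@]3(C)C[C@H]2O1 | intermediate
21 | lithium 8β-hydroxy-3β-[(E)-3-methylpent-2-enoyloxy]eudesma-4,11(13)-dien-12-oate | [Li+].[O-]C(=O)C(=C)[C@H]1CC2=C(C)[C@@H](OC(=O)/C=C(\C)CC)CC[C@]2(C)C[C@H]1O | intermediate
22 | methyl 8β-hydroxy-3β-[(E)-3-methylpent-2-enoyloxy]eudesma-4,11(13)-dien-12-oate | C=C(C(=O)OC)[C@H]1CC2=C(C)[C@@H](OC(=O)/C=C(\C)CC)CC[C@]2(C)C[C@H]1O | intermediate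
23 | methyl 2-[(2R,3R,4aR,7S)-3-acetoxy-4a,8-dimethyl-7-{[(2E)-3-methylpent-2-enoyl]oxy}-1,2,3,4,4a,5,6,7-octahydronaphthalen-2-yl]prop-2-enoate (CNP0118541.1) | C=C(C(=O)OC)[C@H]1CC2=C(C)[C@@H](OC(=O)/C=C(\C)CC)CC[C@]2(C)C[C@H]1OC(C)=O | target

Total step count: 10. Longest linear sequence: 10 steps (1 to 23).

Steps most likely to fail

Step 5. The acylium ion may be intercepted by the enol form of the C8 ketone, or the Lewis acid may move the exocyclic double bond into ring B before the C–C bond forms, which would divert the acylation to C6 and a bridged ketone. The fallback sets out from 10 by way of its acyl chloride 11. Reduction with Bu3SnH and Pd(PPh3)4 would give the aldehyde F1. Me2AlCl in CH2Cl2 at −78 °C should then trigger an intramolecular carbonyl-ene reaction in which C3 bonds to C4 and a C6 hydrogen is transferred, giving the homoallylic alcohol F2 with a C5=C6 alkene. Dess–Martin oxidation would give the β,γ-unsaturated diketone F3, which DBU should isomerise to the more substituted conjugated enone while equilibrating C7, so that the sequence comes back to the route at 13.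

Step 4. Deprotonation may lose its preference for C7 over C9, the carboxylate may be O-alkylated, and proton transfer between enolates may lead to dialkylation. The fallback sets out from 9 and uses a Stork enamine alkylation instead of a lithium enolate. Pyrrolidine (benzene, water removal) should give the less substituted enamine F4 with the C7=C8 double bond. Methyl bromoacetate in acetonitrile would alkylate it at C7 to the iminium bromide F5, and buffered aqueous hydrolysis (NaOAc/AcOH) comes back to the route at 10.

Step 9. Hydroxide may also cleave the C3 ester or add to the methylene group, and the hydroxy ester may relactonise before or during the acetylation of step 10. The fallback sets out from 18 and reverses the order of events. LiOH followed by MeI in DMF would give, by way of the lithium carboxylate F6, the diol ester F7. Steglich esterification with one equivalent of 19 at low temperature should then acylate the more accessible allylic 3β-hydroxyl selectively, which comes back to the route at 22.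

Further compounds
F1 | step 5 | methyl 2-[(5R)-4-ethylidene-5-methyl-2-oxo-5-(3-oxopropyl)cyclohexyl]acetate (E/Z and C7 mixture) | O=CCC[C@]1(C)CC(=O)C(CC(=O)OC)CC1=CC
F2 | step 5 | methyl 3-hydroxy-8-oxo-13-noreudesm-5-en-12-oate (mixture at C3, C4 and C7, 10β-methyl) | COC(=O)CC1C=C2C(C)C(O)CC[C@]2(C)CC1=O
F3 | step 5 | methyl 3,8-dioxo-13-noreudesm-5-en-12-oate (mixture at C4 and C7, 10β-methyl) | COC(=O)CC1C=C2C(C)C(=O)CC[C@]2(C)CC1=O
F4 | step 4 | 3-[(1R)-2-ethylidene-1-methyl-5-(pyrrolidin-1-yl)cyclohex-4-en-1-yl]propanoic acid | OC(=O)CC[C@]1(C)CC(N2CCCC2)=CCC1=CC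
F5 | step 4 | 1-[(5R)-5-(2-carboxyethyl)-4-ethylidene-2-(2-methoxy-2-oxoethyl)-5-methylcyclohexylidene]pyrrolidinium bromide | OC(=O)CC[C@]1(C)CC(=[N+]2CCCC2)C(CC(=O)OC)CC1=CC.[Br-]
F6 | step 9 | lithium 3β,8β-dihydroxyeudesma-4,11(13)-dien-12-oate | [Li+].[O-]C(=O)C(=C)[C@H]1CC2=C(C)[C@@H](O)CC[C@]2(C)C[C@H]1O
F7 | step 9 | methyl 3β,8β-dihydroxyeudesma-4,11(13)-dien-12-oate | C=C(C(=O)OC)[C@H]1CC2=C(C)[C@@H](O)CC[C@]2(C)C[C@H]1O
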